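**Plan**

- Retrosynthesis: both pyranone rings are cut back (lactone C–O and C5'–C6' bonds) to formyl groups on C3 and C4 of the cyclobutane. The two formyl carbons are rejoined as the cis-diol of a second, sacrificial cyclobutane. That ring is cut at its bonds to C3 and C4 ([2+2] with vinylene carbonate), and the first ring at C1–C4 and C2–C3 ([2+2] of maleic anhydride with but-2-yne).
- Forward: ring A (dimethylcyclobutene anhydride), then ring B fused onto it (ladder), then ring B opened by glycol cleavage, then both pyranones grown at once by dianion aldol, oxidation and lactonisation, then O-methylation and ester cleavage.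
- Enabling feature: C3 and C4 are adjacent quaternary ring carbons, each carrying a methyl and a pyranone C6 carbon of acyl oxidation level. The two pyranones are cis to each other and trans to the C1/C2 carboxyls. This is the imprint of a two-carbon unit added to the convex face of the C6=C7 bond of a cis-fused 6,7-dimethyl-3-oxabicyclo[3.2.0]heptene.
- Stereochemistry: the cis carboxyls come from the anhydride ring of maleic anhydride, and the two quaternary centres from exo-face attack in the second photocycloaddition. The target is meso, so no absolute control is needed, and every other stereocentre made on the way is destroyed later.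

Key step: step 2

Remark: all symmetric intermediates are meso; the half-ester of step 3 is racemic (one enantiomer drawn); the double aldol adduct of step 7 is a mixture of side-chain diastereomers (drawn without descriptors there); enolisable compounds are drawn as one tautomer.

**Route**

Step 1
Reactants: 1 maleic anhydride; 2 but-2-yne
Product: 3 cis-6,7-dimethyl-3-oxabicyclo[3.2.0]hept-6-ene-2,4-dione (meso)
Conditions: hν (Pyrex, λ > 300 nm), PhCOMe (0.1 equiv), 2 (5 equiv), MeCN, 0 °C, stopped at partial conversion of 1
Reagents that add atoms: none
Why: Sensitised [2+2] photocycloaddition of triplet maleic anhydride to the alkyne through a 1,4-biradical that closes to the cyclobutene; the two bridgehead CH centres can only be cis because the five-membered anhydride ring ties them together, and excess alkyne with partial conversion holds back further addition of 1 to the product.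

Step 2
Reactants: 3 cis-6,7-dimethyl-3-oxabicyclo[3.2.0]hept-6-ene-2,4-dione; 4 vinylene carbonate
Product: 5 ladder adduct, 1,4-dimethylbicyclo[2.2.0]hexane with the cis-2,3-dicarboxylic anhydride on the exo face (cis to the bridgehead methyls) and the cis-5,6-cyclic carbonate, oxygens exo (meso)
Conditions: hν (Pyrex, about 300 nm), acetone (solvent and sensitiser), 4 (3 equiv, added in portions), 0–10 °C, degassed
Reagents that add atoms: none
Why: Triplet energy transfer from acetone gives triplet vinylene carbonate, which adds to the strained C6=C7 bond of 3 to a triplet 1,4-biradical that, after spin inversion, forms the second C–C bond; the closest known reaction type is the sensitised [2+2] photocycloaddition of vinylene carbonate or maleic anhydride to cycloalkenes and cyclobutenes, which gives ladder-type bicyclo[2.2.0]hexanes. The one ring formed, ring B, closes by radical–radical recombination of this biradical, and both new bonds must end on the same face because a four-membered ring can only be cis-fused to ring A. The two quaternary centres C1 and C4 are set by the face of attack: the cup-shaped bicyclo[3.2.0]heptene exposes its convex face, anti to the anhydride ring, so the new bonds lie trans to the anhydride carbonyls and both methyls are pushed onto the anhydride face. The carbonate-bearing centres C5 and C6 are held cis by the ring of 4; their orientation relative to ring A (anti expected) does not matter, because both carbons become carbonyl carbons and either isomer converges in step 6. The step therefore needs facial selectivity, secured by the fused anhydride ring, and cross-addition in preference to dimerisation of 4, helped by the ring strain of the tetrasubstituted cyclobutene, which cannot dissipate triplet energy by twisting, and by keeping the stationary concentration of 4 low.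

Step 3
Reactants: 5 ladder adduct
Product: 6 mono-tert-butyl half-ester of the ladder adduct: 3-(tert-butoxycarbonyl)-1,4-dimethylbicyclo[2.2.0]hexane-2-carboxylic acid 5,6-cyclic carbonate, ester and acid cis (racemic)
Conditions: t-BuOH (excess), DMAP (0.2 equiv), toluene, 80 °C
Reagents that add atoms: tert-butanol, CC(C)(C)O
Why: DMAP-catalysed alcoholysis of a cyclic anhydride (nucleophilic acyl substitution via the acylpyridinium) stops at the half-ester because the acid formed is no acylating agent; the less electrophilic cyclic carbonate is expected to stay closed, and no stereocentre is touched.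

Step 4
Reactants: 6 half-ester
Product: 7 di-tert-butyl 1,4-dimethylbicyclo[2.2.0]hexane-2,3-dicarboxylate 5,6-cyclic carbonate, esters cis to each other and to the methyls (meso)
Conditions: Cl3CC(=NH)Ot-Bu (3 equiv), BF3·OEt2 (5 mol %), CH2Cl2/cyclohexane, rt
Reagents that add atoms: tert-butyl 2,2,2-trichloroacetimidate, CC(C)(C)OC(=N)C(Cl)(Cl)Cl
Why: Acid-catalysed O-alkylation of the carboxylic acid by the trichloroacetimidate (tert-butyl cation transfer) never activates the carboxyl carbon, so the cis half-ester cannot close back to the anhydride.

Step 5
Reactants: 7 diester carbonate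
Product: 8 di-tert-butyl 5,6-dihydroxy-1,4-dimethylbicyclo[2.2.0]hexane-2,3-dicarboxylate, cis-diol, hydroxyls exo (meso)
Conditions: K2CO3 (0.2 equiv), MeOH, 0 °C to rt
Reagents that add atoms: none
Why: Methoxide-catalysed transesterification of the strained five-membered cyclic carbonate releases the cis-diol with retention at both carbinol carbons, while the hindered tert-butyl esters resist methanolysis.

Step 6
Reactants: 8 diol
Product: 9 di-tert-butyl (1R,2S,3R,4S)-3,4-diformyl-3,4-dimethylcyclobutane-1,2-dicarboxylate (meso; esters and methyls on one face, formyl groups on the other)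
Conditions: NaIO4 on silica gel, CH2Cl2, rt
Reagents that add atoms: none
Why: Periodate glycol cleavage through the cyclic periodate ester is favoured by the nearly eclipsed cis-diol on the four-membered ring and by release of the bicyclo[2.2.0]hexane strain; the formyl-bearing carbons are quaternary and cannot epimerise, so the configuration from step 2 is kept.

Step 7
Reactants: 9 dialdehyde; 10 methyl 2-methyl-3-oxobutanoate
Product: 11 di-tert-butyl 3,4-bis(1-hydroxy-5-methoxy-4-methyl-3,5-dioxopentyl)-3,4-dimethylcyclobutane-1,2-dicarboxylate (ring configuration as in 9; mixture of side-chain diastereomers)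
Conditions: 10 (4.4 equiv), LiN(iPr)2 (8.8 equiv), THF, −78 to 0 °C; then 9, −78 to −30 °C; AcOH quench at −78 °C
Reagents that add atoms: none
Why: Two-directional γ-selective aldol addition of the β-keto ester dianion, whose terminal enolate carbon attacks each neopentyl aldehyde while the tert-butyl esters are too hindered to be acylated; the lactolate formed reversibly when the first aldolate adds to the neighbouring formyl group should reopen under excess dianion, and the new carbinol and α-methyl centres need no control because steps 8 and 9 erase them.

Step 8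
Reactants: 11 double aldol adduct
Product: 12 di-tert-butyl (1R,2S,3R,4S)-3,4-bis(5-methoxy-4-methyl-3,5-dioxopentanoyl)-3,4-dimethylcyclobutane-1,2-dicarboxylate (epimers at the side-chain methine)
Conditions: Dess–Martin periodinane (2.5 equiv), CH2Cl2, 0 °C to rt
Reagents that add atoms: none
Why: Dess–Martin oxidation of the two secondary alcohols gives the 3,5-dioxo ester arms under near-neutral conditions that leave the tert-butyl esters and the ring stereocentres untouched.

Step 9
Reactants: 12 bis(dioxo ester)
Product: 13 di-tert-butyl (1R,2S,3R,4S)-3,4-bis(4-hydroxy-3-methyl-2-oxo-2H-pyran-6-yl)-3,4-dimethylcyclobutane-1,2-dicarboxylate (meso)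
Conditions: DBU (4 equiv), toluene, rt to 60 °C; dilute aqueous acid work-up
Reagents that add atoms: none
Why: Base-mediated enol-lactonisation, in which the enolate oxygen of the ketone next to the ring acylates itself on the methyl ester (6-exo-trig), gives each 4-hydroxy-2-pyranone; it is driven by loss of methanol and by the conjugated pyranone, and the side-chain stereocentres vanish.

Step 10
Reactants: 13 bis(hydroxypyranone)
Product: 14 di-tert-butyl (1R,2S,3R,4S)-3,4-bis(4-methoxy-3-methyl-2-oxo-2H-pyran-6-yl)-3,4-dimethylcyclobutane-1,2-dicarboxylate (meso)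
Conditions: Me2SO4 (3 equiv), K2CO3 (4 equiv), acetone, rt to 40 °C
Reagents that add atoms: dimethyl sulfate, COS(=O)(=O)OC
Why: O-Methylation of the vinylogous acid (Williamson-type alkylation) with the hard electrophile dimethyl sulfate and K2CO3 in acetone favours the 4-methoxy-2-pyranone over the isomeric 2-methoxy-4-pyranone and over C-methylation at C3.

Step 11
Reactants: 14 bis(methoxypyranone) di-tert-butyl ester
Product: 15 (1R,2S,3R,4S)-3,4-bis(4-methoxy-3-methyl-2-oxo-2H-pyran-6-yl)-3,4-dimethylcyclobutane-1,2-dicarboxylic acid (meso; carboxyls and methyls on one face, pyranones on the other)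
Conditions: CF3CO2H/CH2Cl2 (1:2), 0 °C to rt
Reagents that add atoms: none
Why: Acidolysis of the tert-butyl esters by the E1 pathway (loss of 2-methylpropene) frees both carboxylic acids without any base or nucleophile that could open the methoxypyranones or epimerise C1 and C2.

**Compound list**

1 | maleic anhydride | O=C1OC(=O)C=C1 | starting material
2 | but-2-yne | CC#CC | starting material
3 | cis-6,7-dimethyl-3-oxabicyclo[3.2.0]hept-6-ene-2,4-dione (meso) | CC1=C(C)[C@H]2C(=O)OC(=O)[C@@H]12 | intermediate
4 | vinylene carbonate (1,3-dioxol-2-one) | O=C1OC=CO1 | starting material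
5 | ladder adduct: 1,4-dimethylbicyclo[2.2.0]hexane-2,3-dicarboxylic anhydride 5,6-cyclic carbonate, anhydride cis to the methyls, carbonate oxygens exo (meso) | O=C1O[C@@H]4[C@@]2(C)[C@H](C(=O)O3)[C@H](C3=O)[C@@]2(C)[C@@H]4O1 | intermediate
6 | mono-tert-butyl half-ester of 5 (racemic, one enantiomer drawn) | O=C1O[C@@H]4[C@@]2(C)[C@H](C(=O)OC(C)(C)C)[C@H](C(=O)O)[C@@]2(C)[C@@H]4O1 | intermediate
7 | di-tert-butyl 1,4-dimethylbicyclo[2.2.0]hexane-2,3-dicarboxylate 5,6-cyclic carbonate (meso) | O=C1O[C@@H]4[C@@]2(C)[C@H](C(=O)OC(C)(C)C)[C@H](C(=O)OC(C)(C)C)[C@@]2(C)[C@@H]4O1 | intermediate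
8 | di-tert-butyl 5,6-dihydroxy-1,4-dimethylbicyclo[2.2.0]hexane-2,3-dicarboxylate, cis-diol (meso) | O[C@@H]1[C@@]2(C)[C@H](C(=O)OC(C)(C)C)[C@H](C(=O)OC(C)(C)C)[C@@]2(C)[C@@H]1O | intermediate
9 | di-tert-butyl (1R,2S,3R,4S)-3,4-diformyl-3,4-dimethylcyclobutane-1,2-dicarboxylate (meso) | O=C[C@@]1(C)[C@H](C(=O)OC(C)(C)C)[C@H](C(=O)OC(C)(C)C)[C@@]1(C)C=O | intermediate
10 | methyl 2-methyl-3-oxobutanoate | CC(=O)C(C)C(=O)OC | starting material
11 | di-tert-butyl 3,4-bis(1-hydroxy-5-methoxy-4-methyl-3,5-dioxopentyl)-3,4-dimethylcyclobutane-1,2-dicarboxylate (diastereomer mixture in the side chains) | COC(=O)C(C)C(=O)CC(O)[C@@]1(C)[C@H](C(=O)OC(C)(C)C)[C@H](C(=O)OC(C)(C)C)[C@@]1(C)C(O)CC(=O)C(C)C(=O)OC | intermediate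
12 | di-tert-butyl (1R,2S,3R,4S)-3,4-bis(5-methoxy-4-methyl-3,5-dioxopentanoyl)-3,4-dimethylcyclobutane-1,2-dicarboxylate | COC(=O)C(C)C(=O)CC(=O)[C@@]1(C)[C@H](C(=O)OC(C)(C)C)[C@H](C(=O)OC(C)(C)C)[C@@]1(C)C(=O)CC(=O)C(C)C(=O)OC | intermediate
13 | di-tert-butyl (1R,2S,3R,4S)-3,4-bis(4-hydroxy-3-methyl-2-oxo-2H-pyran-6-yl)-3,4-dimethylcyclobutane-1,2-dicarboxylate (meso) | Oc1cc([C@@]2(C)[C@H](C(=O)OC(C)(C)C)[C@H](C(=O)OC(C)(C)C)[C@@]2(C)c2cc(O)c(C)c(=O)o2)oc(=O)c1C | intermediate
14 | di-tert-butyl (1R,2S,3R,4S)-3,4-bis(4-methoxy-3-methyl-2-oxo-2H-pyran-6-yl)-3,4-dimethylcyclobutane-1,2-dicarboxylate (meso) | COc1cc([C@@]2(C)[C@H](C(=O)OC(C)(C)C)[C@H](C(=O)OC(C)(C)C)[C@@]2(C)c2cc(OC)c(C)c(=O)o2)oc(=O)c1C | intermediate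
15 | (1R,2S,3R,4S)-3,4-bis(4-methoxy-3-methyl-2-oxo-2H-pyran-6-yl)-3,4-dimethylcyclobutane-1,2-dicarboxylic acid (meso) | COc1cc([C@@]2(C)[C@H](C(=O)O)[C@H](C(=O)O)[C@@]2(C)c2cc(OC)c(C)c(=O)o2)oc(=O)c1C | target

**Count**

Total steps: 11. Longest linear sequence: 11 steps (1 to 15).

**Steps most likely to fail**

Step 2. The excitation may be wasted: triplet vinylene carbonate can dimerise, excited acetone can add to either alkene as an oxetane (Paternò–Büchi), and the crowded 1,4-biradical can revert, so cross-addition to the tetrasubstituted alkene may stall. The fallback exchanges the order of the two photocycloadditions, so that the ladder-forming event uses triplet maleic anhydride, the more efficient partner, whose addition to 1,2-dimethylcyclobutenes is the known over-reaction of step 1. It sets out from 2 and 4: acetone-sensitised addition of 4 to but-2-yne should give cis-6,7-dimethyl-2,4-dioxabicyclo[3.2.0]hept-6-en-3-one F1. Acetophenone-sensitised addition of 1 to the face of F1 anti to the carbonate, with the anhydride turned away from ring B, comes back to the route at 5. In this order the methyl/carboxyl relationship rests on the anti orientation of the incoming anhydride, so the syn isomer would have to be removed by crystallisation.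

Step 7. After the first addition the aldolate oxygen closes onto the neighbouring formyl group; if this lactolate does not reopen at temperatures the dianion and the aldolate tolerate, the reaction stops at mono-addition, or retro-aldol and premature lactonisation take over on warming. The fallback replaces the basic dianion by a Lewis-acid-mediated vinylogous Mukaiyama aldol, in which the aldolate oxygen is held as a boron or silyl species and cannot add to the second aldehyde. It sets out from 9: ketoester 10 is converted (Me3SiCl/Et3N, then LiN(iPr)2/Me3SiCl) into 1-methoxy-2-methyl-1,3-bis(trimethylsilyloxy)buta-1,3-diene F2. F2 is added to 9 with BF3·OEt2 in CH2Cl2 at −78 °C, and mild aqueous acid work-up comes back to the route at 11.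

Step 9. Under DBU the two neighbouring tricarbonyl arms form a 1,4-diketone pattern and may condense with each other (intramolecular aldol to a fused cyclopentenone), or suffer retro-Claisen cleavage, in competition with enol-lactonisation. The fallback closes the lactones at the alcohol oxidation level, where no such pattern exists, and adjusts the oxidation state last. It sets out from 11: K2CO3 in MeOH followed by acidification should give di-tert-butyl 3,4-bis(4-hydroxy-3-methyl-2-oxo-5,6-dihydro-2H-pyran-6-yl)-3,4-dimethylcyclobutane-1,2-dicarboxylate F3. Me2SO4/K2CO3 in acetone gives the corresponding bis(4-methoxy-5,6-dihydro-2-pyranone) F4, and dehydrogenation with DDQ in hot dioxane comes back to the route at 14.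

**Further compounds**

F1 | step 2 | cis-6,7-dimethyl-2,4-dioxabicyclo[3.2.0]hept-6-en-3-one | CC1=C(C)[C@H]2OC(=O)O[C@@H]12
F2 | step 7 | 1-methoxy-2-methyl-1,3-bis(trimethylsilyloxy)buta-1,3-diene | COC(O[Si](C)(C)C)=C(C)C(=C)O[Si](C)(C)C
F3 | step 9 | di-tert-butyl 3,4-bis(4-hydroxy-3-methyl-2-oxo-5,6-dihydro-2H-pyran-6-yl)-3,4-dimethylcyclobutane-1,2-dicarboxylate | CC1=C(O)CC(OC1=O)[C@@]2(C)[C@H](C(=O)OC(C)(C)C)[C@H](C(=O)OC(C)(C)C)[C@@]2(C)C1CC(O)=C(C)C(=O)O1
F4 | step 9 | di-tert-butyl 3,4-bis(4-methoxy-3-methyl-2-oxo-5,6-dihydro-2H-pyran-6-yl)-3,4-dimethylcyclobutane-1,2-dicarboxylate | CC1=C(OC)CC(OC1=O)[C@@]2(C)[C@H](C(=O)OC(C)(C)C)[C@H](C(=O)OC(C)(C)C)[C@@]2(C)C1CC(OC)=C(C)C(=O)O1
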